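C6 is the feature on which the plan rests. It is the allylic carbinol carbon next to the ring-cis (Z) C4=C5 alkene of the ten-membered carbocycle, and it also carries the ring oxygen of the fused γ-lactone (O–C6–C7–C11–C12), so C5–C6 is cut as alkenyl-metal plus aldehyde. Numbering: C1/C10 oxirane, C14 = CH2OH on C10, C15 = CH3 on C4, C7 ring fusion, C8 ester carbinol, C11–C13 methylene-lactone carbons.
Target ⇒ trans-lactone (C14–OPMB, C8–OTBS, no C13) ⇒ C6-hydroxy C12-methyl ester ⇒ cut C5–C6: open-chain epoxy aldehyde ending in the (Z)-1-iodo-2-methylalkene, closed with CrCl2/NiCl2.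
That aldehyde ⇒ cut C7–C8: anti-selective (E)-allylboration of the C8 β,γ-epoxy aldehyde by a C6/C7/C11/C12 allylborane made from methyl penta-3,4-dienoate. The vinyl group left on C7 is the latent C6 aldehyde.
C8 aldehyde ⇒ Sharpless epoxidation of a (Z)-allylic alcohol (sets C1, C10) ⇒ Still–Gennari olefination (C1=C10) of (Z)-5-iodo-4-methylpent-4-enal with an α-prenylated phosphonoacetate (prenyl = C9 plus masked C8). The iodoalkene comes from carbocupration of propyne.
Ring order: oxirane, then the ten-membered carbocycle (key step), then the γ-lactone.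

Key step: step 14

Remark: C-locants and the CIP descriptors attached to them follow the numbering above. The descriptor at C7 changes with the groups on C6, O6 and O8 although the spatial arrangement stays the same.

Step 1
Reactants: 1 2-(2-bromoethyl)-1,3-dioxolane; 2 propyne
Product: 6 2-[(3Z)-4-iodo-3-methylbut-3-en-1-yl]-1,3-dioxolane, via Grignard reagent 3 (not isolated), via alkylcopper 4 (not isolated), via (Z)-alkenylcopper 5 (not isolated)
Conditions: Mg, THF, ≤30 °C; CuBr·SMe2, Et2O/Me2S, −45 °C; 2 (excess), −25 °C; I2, −50 → 0 °C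
Reagents that add atoms: iodine, II
Why: Normant carbocupration adds the alkyl group and copper syn across propyne with copper on the terminal carbon, and iodinolysis of the C–Cu bond with retention leaves C3 cis to iodine, so the Z geometry of C4=C5 is fixed before any ring exists.

Step 2
Reactants: 6 2-[(3Z)-4-iodo-3-methylbut-3-en-1-yl]-1,3-dioxolane
Product: 7 (4Z)-5-iodo-4-methylpent-4-enal
Conditions: 1 M HCl, THF, 40 °C
Reagents that add atoms: water, O
Why: Acid-catalysed acetal hydrolysis frees the C1 aldehyde, and the iodoalkene is inert to dilute aqueous acid.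

Step 3
Reactants: 8 methyl bis(2,2,2-trifluoroethyl)phosphonoacetate; 9 1-bromo-3-methylbut-2-ene
Product: 11 methyl 2-[bis(2,2,2-trifluoroethoxy)phosphoryl]-5-methylhex-4-enoate (racemic), via sodium phosphonate 10 (not isolated)
Conditions: NaH, THF/DMF, 0 °C; 9, 0 °C → rt
Reagents that add atoms: none
Why: C-alkylation of the stabilised phosphonate anion with a reactive allylic bromide puts C9 and a masked C8 aldehyde on the future C10, which an unsubstituted phosphonoacetate cannot supply, and the electron-rich prenyl alkene is chosen because it can later be cleaved beside the iodoalkene.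

Step 4
Reactants: 11 methyl 2-[bis(2,2,2-trifluoroethoxy)phosphoryl]-5-methylhex-4-enoate; 7 (4Z)-5-iodo-4-methylpent-4-enal
Product: 13 methyl (2Z,6Z)-7-iodo-6-methyl-2-(3-methylbut-2-en-1-yl)hepta-2,6-dienoate, via potassium phosphonate 12 (not isolated)
Conditions: KN(SiMe3)2, 18-crown-6, THF, −78 °C; then 7
Reagents that add atoms: none
Why: In the Still–Gennari olefination the electron-poor trifluoroethyl phosphonate and the crown-separated potassium ion make the kinetic adduct collapse faster than it equilibrates, which places C2 cis to the ester carbon C14 on the new C1=C10 alkene.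

Step 5
Reactants: 13 methyl (2Z,6Z)-7-iodo-6-methyl-2-(3-methylbut-2-en-1-yl)hepta-2,6-dienoate
Product: 14 (2Z,6Z)-7-iodo-6-methyl-2-(3-methylbut-2-en-1-yl)hepta-2,6-dien-1-ol
Conditions: i-Bu2AlH, CH2Cl2, −78 → −20 °C; aq. potassium sodium tartrate
Reagents that add atoms: none
Why: Hydride 1,2-reduction of the enoate stops at the allylic alcohol needed for directed epoxidation and leaves the alkenyl iodide, the prenyl group and both alkene geometries untouched.

Step 6
Reactants: 14 (2Z,6Z)-7-iodo-6-methyl-2-(3-methylbut-2-en-1-yl)hepta-2,6-dien-1-ol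
Product: 15 {(2S,3R)-3-[(3Z)-4-iodo-3-methylbut-3-en-1-yl]-2-(3-methylbut-2-en-1-yl)oxiran-2-yl}methanol
Conditions: Ti(OiPr)4 (0.3 equiv), L-(+)-diethyl tartrate (0.36 equiv), t-BuOOH, 4 Å MS, CH2Cl2, −20 °C
Reagents that add atoms: tert-butyl hydroperoxide, CC(C)(C)OO
Why: Sharpless asymmetric epoxidation touches only the alkene of the allylic alcohol, the L-(+)-tartrate catalyst delivers oxygen to the face that makes C10 S, and syn addition to the Z alkene then makes C1 R with C2 and C9 trans on the oxirane.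

Step 7
Reactants: 15 {(2S,3R)-3-[(3Z)-4-iodo-3-methylbut-3-en-1-yl]-2-(3-methylbut-2-en-1-yl)oxiran-2-yl}methanol
Product: 17 (2S,3R)-3-[(3Z)-4-iodo-3-methylbut-3-en-1-yl]-2-{[(4-methoxybenzyl)oxy]methyl}-2-(3-methylbut-2-en-1-yl)oxirane, via sodium alkoxide 16 (not isolated)
Conditions: NaH, 4-methoxybenzyl chloride, Bu4NI (cat.), THF/DMF, 0 °C → rt
Reagents that add atoms: 4-methoxybenzyl chloride, COc1ccc(CCl)cc1
Why: Williamson etherification of the primary alkoxide with an activated benzylic halide should outrun Payne migration of the oxirane, and the PMB ether can be removed oxidatively at the very end.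

Step 8
Reactants: 17 (2S,3R)-3-[(3Z)-4-iodo-3-methylbut-3-en-1-yl]-2-{[(4-methoxybenzyl)oxy]methyl}-2-(3-methylbut-2-en-1-yl)oxirane
Product: 19 2-[(2S,3R)-3-[(3Z)-4-iodo-3-methylbut-3-en-1-yl]-2-{[(4-methoxybenzyl)oxy]methyl}oxiran-2-yl]acetaldehyde, via vicinal diol 18 (not isolated)
Conditions: OsO4 (2 mol %), NaIO4, 2,6-lutidine, dioxane/H2O, 0 °C → rt; used crude
Reagents that add atoms: osmium tetroxide, O=[Os](=O)(=O)=O; sodium periodate, [Na+].[O-]I(=O)(=O)=O
Why: In this Lemieux–Johnson cleavage electrophilic OsO4 should take the trialkyl-substituted prenyl alkene well ahead of the iodine-deactivated C4=C5 alkene, periodate cuts diol 18 as it forms, and the near-neutral buffered medium spares the β,γ-epoxy aldehyde from eliminative opening of the oxirane.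

Step 9
Reactants: 20 prop-2-yn-1-ol; 21 trimethyl orthoacetate
Product: 23 methyl penta-3,4-dienoate, via propargyl ketene acetal 22 (not isolated)
Conditions: EtCO2H (cat.), 110–120 °C, MeOH removed
Reagents that add atoms: none
Why: The Johnson orthoester Claisen rearrangement of ketene acetal 22 is a [3,3] shift that turns the alkyne into a terminal allene and attaches the CH2CO2Me unit (C11, C12) in one operation.

Step 10
Reactants: 24 (+)-α-pinene
Product: 25 (−)-diisopinocampheylborane
Conditions: BH3·SMe2, THF, 0 °C; crystalline solid collected under N2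
Reagents that add atoms: borane–dimethyl sulfide, [BH3-][S+](C)C
Why: Hydroboration of the trisubstituted alkene from the face away from the gem-dimethyl bridge stops at the dialkylborane for steric reasons, and crystallisation in the presence of excess pinene should upgrade the enantiomeric purity.

Step 11
Reactants: 23 methyl penta-3,4-dienoate; 25 (−)-diisopinocampheylborane; 19 2-[(2S,3R)-3-[(3Z)-4-iodo-3-methylbut-3-en-1-yl]-2-{[(4-methoxybenzyl)oxy]methyl}oxiran-2-yl]acetaldehyde
Product: 28 methyl (3S,4R)-3-ethenyl-4-hydroxy-5-[(2S,3R)-3-[(3Z)-4-iodo-3-methylbut-3-en-1-yl]-2-{[(4-methoxybenzyl)oxy]methyl}oxiran-2-yl]pentanoate, via (E)-allylborane 26 (not isolated), via borinate ester 27 (not isolated)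
Conditions: 25 + 23, Et2O, −20 → 20 °C; 19, −78 °C; pH 7 buffer, MeOH, 30% H2O2, 0 °C; crude product silylated at once
Reagents that add atoms: none
Why: In this allene hydroboration and Brown-type allylboration, 25 puts boron on the unsubstituted allene terminus, reversible 1,3-boratropic shifts funnel the allylborane to E isomer 26, its closed chair transition state turns the E geometry into the 7,8-anti array, and the isopinocampheyl groups from (+)-α-pinene select the aldehyde face that gives 8R, all under neutral −78 °C conditions that an enolisable, elimination-prone aldehyde tolerates and that anti-selective imide aldol methods do not offer.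

Step 12
Reactants: 28 methyl (3S,4R)-3-ethenyl-4-hydroxy-5-[oxiranyl]pentanoate (oxirane as in 19)
Product: 29 methyl (3S,4R)-4-[(tert-butyldimethylsilyl)oxy]-3-ethenyl-5-[(2S,3R)-3-[(3Z)-4-iodo-3-methylbut-3-en-1-yl]-2-{[(4-methoxybenzyl)oxy]methyl}oxiran-2-yl]pentanoate
Conditions: TBSOTf, 2,6-lutidine, CH2Cl2, −78 °C
Reagents that add atoms: tert-butyldimethylsilyl trifluoromethanesulfonate, CC(C)(C)[Si](C)(C)OS(=O)(=O)C(F)(F)F
Why: O-silylation with the triflate and a hindered pyridine base is fast at −78 °C even for a flanked secondary alcohol, which blocks lactonisation of O8 onto C12 and should outrun Lewis-acid opening of the oxirane.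

Step 13
Reactants: 29 methyl (3S,4R)-4-[(tert-butyldimethylsilyl)oxy]-3-ethenyl-5-[oxiranyl]pentanoate (oxirane as in 19)
Product: 31 methyl (3R,4R)-4-[(tert-butyldimethylsilyl)oxy]-3-formyl-5-[(2S,3R)-3-[(3Z)-4-iodo-3-methylbut-3-en-1-yl]-2-{[(4-methoxybenzyl)oxy]methyl}oxiran-2-yl]pentanoate, via vicinal diol 30 (not isolated)
Conditions: OsO4 (2 mol %), NaIO4, 2,6-lutidine, dioxane/H2O, 0 °C → rt; used crude
Reagents that add atoms: osmium tetroxide, O=[Os](=O)(=O)=O; sodium periodate, [Na+].[O-]I(=O)(=O)=O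
Why: Lemieux–Johnson cleavage of the monosubstituted vinyl group, again preferred by OsO4 over the deactivated iodoalkene, gives the C6 aldehyde directly at the right oxidation level, so no C6 alcohol that would lactonise onto the C12 ester is ever stored and C7 should not epimerise in the buffered medium.

Step 14
Reactants: 31 methyl (3R,4R)-4-[(tert-butyldimethylsilyl)oxy]-3-formyl-5-[oxiranyl]pentanoate (open-chain epoxy aldehyde ester ending in the (Z)-iodoalkene)
Product: 34 cyclodecene hydroxy ester (1R,6R,7S,8R,10S; 4Z) bearing C6–OH; C7–CH2CO2Me; C8–OTBS; C1–C10 oxirane; C10–CH2OPMB; C4–CH3, via alkenylchromium dichloride 32 (not isolated), via chromium alkoxide 33 (not isolated)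
Conditions: CrCl2 (15 equiv), NiCl2 (0.15 equiv), degassed DMSO/THF 3:1, 31 added over 12 h (final 0.003 M), 25 °C; aq. NH4Cl
Reagents that add atoms: none
Why: Zerovalent nickel, generated from NiCl2 by CrCl2, inserts into the C5–I bond of 31 with retention of the Z geometry, the alkenyl group passes to trivalent chromium to give 32, and 32 adds 1,2 to the C6 aldehyde to give alkoxide 33, which is hydrolysed on work-up. The closest known reaction type is the Nozaki–Hiyama–Kishi macrocyclisation of an ω-formyl alkenyl iodide, established for medium and large carbocycles. The ten-membered ring closes in a 10-exo-trig mode (C5 attacks the carbonyl carbon and the oxygen stays outside the ring), helped by two turn elements already in the chain, the cis C4=C5 alkene and the trans-substituted C1–C10 oxirane, and by slow addition at high dilution. The one new stereocentre, C6, is controlled by C7 and C8: in the Felkin–Anh arrangement the C8 branch stands anti to incoming C5, and in this 7,8-anti β-silyloxy aldehyde the 1,2-preference and the polar 1,3-anti preference reinforce each other, both pointing to the 6R carbinol (O6 syn to C11, anti to O8). The step needs chemoselectivity for the aldehyde over methyl ester, oxirane, silyl ether and PMB ether, which the low basicity and carbonyl selectivity of the alkenylchromium species secure, and geometric fidelity at C4=C5, which the stereoretentive nickel-to-chromium relay secures.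

Step 15
Reactants: 34 cyclodecene hydroxy ester
Product: 35 trans-fused γ-lactone (1R,6R,7S,8R,10S; 4Z): as 34 but O6 acylated by C12
Conditions: PPTS (0.2 equiv), 4 Å MS, benzene, 45 °C
Reagents that add atoms: none
Why: Intramolecular transesterification (5-exo-trig) of a γ-hydroxy methyl ester is entropically driven and needs only a weak acid, chosen because strong acid would provoke transannular attack of the C4=C5 alkene on the C1–C10 oxirane, and since C6 and C7 are untouched the lactone is trans-fused.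

Step 16
Reactants: 35 trans-fused γ-lactone
Product: 37 C11-(dimethylaminomethyl) lactone (C11 epimers), via lithium enolate 36 (not isolated)
Conditions: LiN(i-Pr)2, THF, −78 °C; Me2N=CH2 iodide, −78 → 0 °C
Reagents that add atoms: dimethyl(methylidene)ammonium iodide, C=[N+](C)C.[I-]
Why: Kinetic deprotonation at the only lactone α-carbon (C11) and Mannich reaction of enolate 36 with Eschenmoser's salt brings in C13, and the new C11 centre is of no consequence because it becomes sp2 in the next step.

Step 17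
Reactants: 37 C11-(dimethylaminomethyl) lactone
Product: 39 α-methylene-γ-lactone (1R,6R,7S,8R,10S; 4Z) bearing C8–OTBS; C14–OPMB, via trimethylammonium iodide 38 (not isolated)
Conditions: MeI, THF, rt; sat. aq. NaHCO3/CH2Cl2, rt
Reagents that add atoms: none
Why: Exhaustive N-methylation followed by mild-base Hofmann-type β-elimination of trimethylamine from 38 unveils the exocyclic C11=C13 alkene without nucleophiles that would add to it.

Step 18
Reactants: 39 α-methylene-γ-lactone silyl ether
Product: 40 C8 alcohol (1R,6R,7R,8R,10S; 4Z) bearing C14–OPMB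
Conditions: Bu4NF/AcOH (1:1), THF, 0 °C → rt
Reagents that add atoms: none
Why: Fluoride-induced Si–O cleavage buffered with acetic acid keeps the liberated O8 protonated, which should suppress translactonisation to O8 and conjugate addition to the methylene lactone while PMB ether and oxirane stay intact.

Step 19
Reactants: 40 C8 alcohol
Product: 41 C8 isobutyrate (1R,6R,7R,8R,10S; 4Z) bearing C14–OPMB
Conditions: (i-PrCO)2O, Et3N, DMAP (cat.), CH2Cl2, 0 °C → rt
Reagents that add atoms: isobutyric anhydride, CC(C)C(=O)OC(=O)C(C)C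
Why: DMAP-catalysed acyl transfer to the only free hydroxyl group installs the isobutyrate with retention at C8.

Step 20
Reactants: 41 C8 isobutyrate PMB ether
Product: 42 CNP0247143.1 (1R,6R,7R,8R,10S; 4Z)
Conditions: DDQ, CH2Cl2/pH 7 buffer 10:1, 0 °C
Reagents that add atoms: none
Why: In this oxidative PMB cleavage DDQ takes hydride only from the electron-rich benzylic position, water hydrolyses the oxocarbenium ion, and the buffered two-phase medium should leave oxirane, both esters and the methylene lactone untouched.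

Compound list
1 | 2-(2-bromoethyl)-1,3-dioxolane | BrCCC1OCCO1 | starting material
2 | propyne | CC#C | starting material
3 | [2-(1,3-dioxolan-2-yl)ethyl]magnesium bromide (not isolated) | Br[Mg]CCC1OCCO1 | intermediate
4 | [2-(1,3-dioxolan-2-yl)ethyl]copper (not isolated) | [Cu]CCC1OCCO1 | intermediate
5 | [(1Z)-4-(1,3-dioxolan-2-yl)-2-methylbut-1-en-1-yl]copper (not isolated) | O1CCOC1CC/C(C)=C\[Cu] | intermediate
6 | 2-[(3Z)-4-iodo-3-methylbut-3-en-1-yl]-1,3-dioxolane | O1CCOC1CC/C(C)=C\I | intermediate
7 | (4Z)-5-iodo-4-methylpent-4-enal | O=CCC/C(C)=C\I | intermediate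
8 | methyl bis(2,2,2-trifluoroethyl)phosphonoacetate | COC(=O)CP(=O)(OCC(F)(F)F)OCC(F)(F)F | starting material
9 | 1-bromo-3-methylbut-2-ene | CC(C)=CCBr | starting material
10 | sodium salt of 8 (not isolated) | [Na+].COC(=O)[CH-]P(=O)(OCC(F)(F)F)OCC(F)(F)F | intermediate
11 | methyl 2-[bis(2,2,2-trifluoroethoxy)phosphoryl]-5-methylhex-4-enoate (racemic) | COC(=O)C(CC=C(C)C)P(=O)(OCC(F)(F)F)OCC(F)(F)F | intermediate
12 | potassium salt of 11 (not isolated) | [K+].COC(=O)[C-](CC=C(C)C)P(=O)(OCC(F)(F)F)OCC(F)(F)F | intermediate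
13 | methyl (2Z,6Z)-7-iodo-6-methyl-2-(3-methylbut-2-en-1-yl)hepta-2,6-dienoate | COC(=O)/C(CC=C(C)C)=C\CC/C(C)=C\I | intermediate
14 | (2Z,6Z)-7-iodo-6-methyl-2-(3-methylbut-2-en-1-yl)hepta-2,6-dien-1-ol | OC/C(CC=C(C)C)=C\CC/C(C)=C\I | intermediate
15 | {(2S,3R)-3-[(3Z)-4-iodo-3-methylbut-3-en-1-yl]-2-(3-methylbut-2-en-1-yl)oxiran-2-yl}methanol | CC(C)=CC[C@@]1(CO)O[C@@H]1CC/C(C)=C\I | intermediate
16 | sodium alkoxide of 15 (not isolated) | [Na+].CC(C)=CC[C@@]1(C[O-])O[C@@H]1CC/C(C)=C\I | intermediate
17 | PMB ether of 15 | CC(C)=CC[C@@]1(COCc2ccc(OC)cc2)O[C@@H]1CC/C(C)=C\I | intermediate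
18 | vicinal diol from the prenyl alkene of 17 (carbinol epimers, not isolated) | CC(C)(O)C(O)C[C@@]1(COCc2ccc(OC)cc2)O[C@@H]1CC/C(C)=C\I | intermediate
19 | 2-[(2S,3R)-3-[(3Z)-4-iodo-3-methylbut-3-en-1-yl]-2-{[(4-methoxybenzyl)oxy]methyl}oxiran-2-yl]acetaldehyde | O=CC[C@@]1(COCc2ccc(OC)cc2)O[C@@H]1CC/C(C)=C\I | intermediate
20 | prop-2-yn-1-ol | OCC#C | starting material
21 | trimethyl orthoacetate | CC(OC)(OC)OC | starting material
22 | 3-[(1-methoxyethenyl)oxy]prop-1-yne (not isolated) | C=C(OC)OCC#C | intermediate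
23 | methyl penta-3,4-dienoate | C=C=CCC(=O)OC | intermediate
24 | (+)-α-pinene (1R,5R) | CC1=CC[C@@H]2C[C@H]1C2(C)C | starting material
25 | (−)-diisopinocampheylborane | B([C@@H]1C[C@@H]2C[C@H]([C@H]1C)C2(C)C)[C@@H]1C[C@@H]2C[C@H]([C@H]1C)C2(C)C | intermediate
26 | methyl (3E)-5-(diisopinocampheylboranyl)pent-3-enoate (not isolated) | COC(=O)C/C=C/CB([C@@H]1C[C@@H]2C[C@H]([C@H]1C)C2(C)C)[C@@H]1C[C@@H]2C[C@H]([C@H]1C)C2(C)C | intermediate
27 | O8-diisopinocampheylborinate of 28 (not isolated) | C=C[C@H](CC(=O)OC)[C@H](OB([C@@H]3C[C@@H]4C[C@H]([C@H]3C)C4(C)C)[C@@H]3C[C@@H]4C[C@H]([C@H]3C)C4(C)C)C[C@@]1(COCc2ccc(OC)cc2)O[C@@H]1CC/C(C)=C\I | intermediate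
28 | methyl (3S,4R)-3-ethenyl-4-hydroxy-5-[oxiranyl]pentanoate (oxirane as in 19) | C=C[C@H](CC(=O)OC)[C@H](O)C[C@@]1(COCc2ccc(OC)cc2)O[C@@H]1CC/C(C)=C\I | intermediate
29 | O8-TBS ether of 28 | C=C[C@H](CC(=O)OC)[C@H](O[Si](C)(C)C(C)(C)C)C[C@@]1(COCc2ccc(OC)cc2)O[C@@H]1CC/C(C)=C\I | intermediate
30 | vicinal diol from the vinyl group of 29 (C6 epimers, not isolated) | OCC(O)[C@H](CC(=O)OC)[C@H](O[Si](C)(C)C(C)(C)C)C[C@@]1(COCc2ccc(OC)cc2)O[C@@H]1CC/C(C)=C\I | intermediate
31 | methyl (3R,4R)-4-[(tert-butyldimethylsilyl)oxy]-3-formyl-5-[oxiranyl]pentanoate (key-step precursor) | O=C[C@H](CC(=O)OC)[C@H](O[Si](C)(C)C(C)(C)C)C[C@@]1(COCc2ccc(OC)cc2)O[C@@H]1CC/C(C)=C\I | intermediate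
32 | (Z)-C5 alkenylchromium dichloride of 31 (not isolated) | O=C[C@H](CC(=O)OC)[C@H](O[Si](C)(C)C(C)(C)C)C[C@@]1(COCc2ccc(OC)cc2)O[C@@H]1CC/C(C)=C\[Cr](Cl)Cl | intermediate
33 | O6 chromium dichloride alkoxide of 34 (not isolated) | Cl[Cr](Cl)O[C@@H]1/C=C(/C)CC[C@H]2O[C@]2(COCc3ccc(OC)cc3)C[C@@H](O[Si](C)(C)C(C)(C)C)[C@H]1CC(=O)OC | intermediate
34 | cyclodecene hydroxy ester (1R,6R,7S,8R,10S; 4Z), key-step product | O[C@@H]1/C=C(/C)CC[C@H]2O[C@]2(COCc3ccc(OC)cc3)C[C@@H](O[Si](C)(C)C(C)(C)C)[C@H]1CC(=O)OC | intermediate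
35 | trans-fused γ-lactone (1R,6R,7S,8R,10S; 4Z) | C1C(=O)O[C@@H]2/C=C(/C)CC[C@H]3O[C@]3(COCc4ccc(OC)cc4)C[C@@H](O[Si](C)(C)C(C)(C)C)[C@@H]12 | intermediate
36 | lithium enolate of 35 (not isolated) | [Li+].C1=C([O-])O[C@@H]2/C=C(/C)CC[C@H]3O[C@]3(COCc4ccc(OC)cc4)C[C@@H](O[Si](C)(C)C(C)(C)C)[C@@H]12 | intermediate
37 | C11-(dimethylaminomethyl) lactone (C11 epimers) | CN(C)CC1C(=O)O[C@@H]2/C=C(/C)CC[C@H]3O[C@]3(COCc4ccc(OC)cc4)C[C@@H](O[Si](C)(C)C(C)(C)C)[C@@H]12 | intermediate
38 | trimethylammonium iodide of 37 (not isolated) | [I-].C[N+](C)(C)CC1C(=O)O[C@@H]2/C=C(/C)CC[C@H]3O[C@]3(COCc4ccc(OC)cc4)C[C@@H](O[Si](C)(C)C(C)(C)C)[C@@H]12 | intermediate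
39 | α-methylene-γ-lactone with C8–OTBS and C14–OPMB | C=C1C(=O)O[C@@H]2/C=C(/C)CC[C@H]3O[C@]3(COCc4ccc(OC)cc4)C[C@@H](O[Si](C)(C)C(C)(C)C)[C@@H]12 | intermediate
40 | C8 alcohol with C14–OPMB | C=C1C(=O)O[C@@H]2/C=C(/C)CC[C@H]3O[C@]3(COCc4ccc(OC)cc4)C[C@@H](O)[C@@H]12 | intermediate
41 | C8 isobutyrate with C14–OPMB | C=C1C(=O)O[C@@H]2/C=C(/C)CC[C@H]3O[C@]3(COCc4ccc(OC)cc4)C[C@@H](OC(=O)C(C)C)[C@@H]12 | intermediate
42 | CNP0247143.1 | C=C1C(=O)O[C@@H]2/C=C(/C)CC[C@H]3O[C@]3(CO)C[C@@H](OC(=O)C(C)C)[C@@H]12 | target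

Total step count: 20. Longest linear sequence: 17 steps (1, 2, 4–8, 11–20).

Steps most likely to fail

1) Step 14.
- **Risk:** Intermolecular coupling and simple reduction of the C–I bond may compete with a slow medium-ring closure. The ring-forming conformation may also override the open-chain facial preference at C6.
- **Fallback:** It sets out from 31. The cyclisation is run as described, and if attack on the other aldehyde face prevails it delivers the 6S-epimeric hydroxy ester F1. Its methyl ester is cleaved with Me3SnOH (1,2-dichloroethane, 60 °C) to the hydroxy acid F2. F2 is closed under Mitsunobu conditions (PPh3, DIAD, toluene, 0 °C). The C12 carboxylate then displaces the activated O6 in a 5-exo-tet mode with inversion, so the 6R trans-lactone results and the route is rejoined at 35.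

2) Step 11.
- **Risk:** Z-to-E equilibration of the allylborane may be incomplete, which erodes the anti selectivity. Hydroboration may occur at the internal allene bond, the epoxy aldehyde may undergo eliminative opening before addition, and O8 may lactonise onto C12 during work-up.
- **Fallback:** It sets out from 19 and replaces the allylboration by an Evans syn-aldol followed by Arndt–Eistert homologation.
  - The dibutylboron dienolate of commercial (S)-4-benzyl-3-[(E)-but-2-enoyl]oxazolidin-2-one (n-Bu2BOTf, Et3N, CH2Cl2, −78 °C) should add through its α-carbon to give the α-vinyl syn-aldol imide F3.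
  - Here the vinyl group is C6 and the acyl carbon lies on the C11/C12 side. The syn relation of vinyl and O8 is therefore the same spatial array as the 7,8-anti pattern of 28.
  - Silylation (TBSOTf, 2,6-lutidine, −78 °C) gives the silyl ether F4, and LiOH/H2O2 gives the carboxylic acid F5.
  - Isobutyl chloroformate/N-methylmorpholine gives the mixed anhydride F6, and diazomethane gives the diazoketone F7.
  - Wolff rearrangement (PhCO2Ag, Et3N, MeOH) proceeds with retention at the migrating C7 and inserts C11. The route is rejoined at 29.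

3) Step 1.
- **Risk:** Carbocupration may be sluggish in a medium that still contains THF and a chelating acetal. The Grignard reagent may decay thermally, and homocoupling may occur on iodination.
- **Fallback:** It sets out from 20.
  - Copper-catalysed carbomagnesiation of the magnesium alkoxide (MeMgBr, CuI cat., THF/Et2O, then I2) proceeds through a chelated alkenylmagnesium species and should give (2Z)-3-iodo-2-methylprop-2-en-1-ol F8.
  - CBr4/PPh3 converts it into the allylic bromide F9.
  - Alkylation of the lithium enolate of ethyl acetate (LiN(i-Pr)2, THF/DMPU, −78 °C) gives the ethyl ester F10.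
  - Half-reduction with i-Bu2AlH (CH2Cl2, −78 °C) rejoins the route at 7.

Further compounds
F1 | step 14 | 6S epimer of hydroxy ester 34 | O[C@H]1/C=C(/C)CC[C@H]2O[C@]2(COCc3ccc(OC)cc3)C[C@@H](O[Si](C)(C)C(C)(C)C)[C@H]1CC(=O)OC
F2 | step 14 | 6S hydroxy acid | O[C@H]1/C=C(/C)CC[C@H]2O[C@]2(COCc3ccc(OC)cc3)C[C@@H](O[Si](C)(C)C(C)(C)C)[C@H]1CC(=O)O
F3 | step 11 | (S)-4-benzyl-3-[(2S,3R)-2-ethenyl-3-hydroxy-4-oxiranylbutanoyl]oxazolidin-2-one (oxirane as in 19) | C=C[C@H](C(=O)N1[C@@H](Cc2ccccc2)COC1=O)[C@H](O)C[C@@]3(COCc4ccc(OC)cc4)O[C@@H]3CC/C(C)=C\I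
F4 | step 11 | O8-TBS ether of F3 | C=C[C@H](C(=O)N1[C@@H](Cc2ccccc2)COC1=O)[C@H](O[Si](C)(C)C(C)(C)C)C[C@@]3(COCc4ccc(OC)cc4)O[C@@H]3CC/C(C)=C\I
F5 | step 11 | α-vinyl β-silyloxy carboxylic acid | C=C[C@H](C(=O)O)[C@H](O[Si](C)(C)C(C)(C)C)C[C@@]1(COCc2ccc(OC)cc2)O[C@@H]1CC/C(C)=C\I
F6 | step 11 | isobutyl carbonic mixed anhydride of F5 | C=C[C@H](C(=O)OC(=O)OCC(C)C)[C@H](O[Si](C)(C)C(C)(C)C)C[C@@]1(COCc2ccc(OC)cc2)O[C@@H]1CC/C(C)=C\I
F7 | step 11 | diazoketone from F6 | C=C[C@H](C(=O)C=[N+]=[N-])[C@H](O[Si](C)(C)C(C)(C)C)C[C@@]1(COCc2ccc(OC)cc2)O[C@@H]1CC/C(C)=C\I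
F8 | step 1 | (2Z)-3-iodo-2-methylprop-2-en-1-ol | OC/C(C)=C\I
F9 | step 1 | (1Z)-3-bromo-1-iodo-2-methylprop-1-ene | BrC/C(C)=C\I
F10 | step 1 | ethyl (4Z)-5-iodo-4-methylpent-4-enoate | CCOC(=O)CC/C(C)=C\I
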